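**Retrosynthetic overview**
1. Butenolide: cut the side-chain C–C bond next to the lactone (alkylation of 3-(phenylsulfanyl)oxolan-2-one by a 2-chloroethyl decalin, then sulfoxide elimination).
2. Decalin core: remove the ring A ketone (hydrazone reduction) and the C-methyl group (enolate methylation anti to the axial acetoxymethyl group), back to a bicyclic β-keto ester.
3. Key disconnection: both carbocycles open at once to an acyclic (6Z,10E)-triene β-keto ester; forward, one oxidative radical cascade closes ring A, then ring B, and ends in the exocyclic methylidene.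
4. Triene: crossed Claisen of methyl acetate onto a δ-lactone; the lactone comes from a β-oxido ylide three-component olefination (aldehyde, phosphonium carboxylate, formaldehyde) that fixes the Z alkene.
5. Aldehyde: Ni-catalysed methyl-for-oxygen ring opening of a 5-alkyl-2,3-dihydrofuran (E alkene), made from 2,3-dihydrofuran and a bromo acetal.

Assumption: a telescoped operation whose intermediate is not isolated counts as one step, and 3-(phenylsulfanyl)oxolan-2-one is made in one step rather than bought.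

Bicyclic compounds are named with decahydronaphthalene locants: C1 carries the ester, C4a the acetoxymethyl group, C5 the side chain, C6 the methylidene, and C8a is the ring-fusion CH.

**Step 1**
Reactants: 1 2,3-dihydrofuran; 2 2-(2-bromoethyl)-1,3-dioxolane
Product: 4 5-[2-(1,3-dioxolan-2-yl)ethyl]-2,3-dihydrofuran, via 5-lithio-2,3-dihydrofuran 3 (not isolated)
Conditions: t-BuLi, THF, −78 → 0 °C; then 2, DMPU, 0 °C → rt
Reagents that add atoms: none
Why: α-lithiation of the cyclic enol ether and SN2 alkylation of the vinyllithium by the primary bromide; no stereocentre is formed.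

**Step 2**
Reactants: 4 5-[2-(1,3-dioxolan-2-yl)ethyl]-2,3-dihydrofuran
Product: 5 (3E)-6-(1,3-dioxolan-2-yl)-4-methylhex-3-en-1-ol
Conditions: MeMgBr (3 equiv), NiCl2(PPh3)2 (5 mol%), benzene, reflux
Reagents that add atoms: methylmagnesium bromide, C[Mg]Br
Why: Ni-catalysed Grignard coupling with the enol ether C–O bond (Wenkert-type) replaces the ring oxygen by methyl with retention, so the ring geometry becomes the E trisubstituted alkene.

**Step 3**
Reactants: 5 (3E)-6-(1,3-dioxolan-2-yl)-4-methylhex-3-en-1-ol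
Product: 6 2-[(3E)-6-chloro-3-methylhex-3-en-1-yl]-1,3-dioxolane
Conditions: PPh3, N-chlorosuccinimide, CH2Cl2, 0 °C → rt
Reagents that add atoms: N-chlorosuccinimide, ClN1C(=O)CCC1=O
Why: Appel-type chlorination of the primary alcohol under neutral conditions leaves the acetal and the alkene untouched.

**Step 4**
Reactants: 6 2-[(3E)-6-chloro-3-methylhex-3-en-1-yl]-1,3-dioxolane
Product: 7 (4E)-7-chloro-4-methylhept-4-enal
Conditions: 1 M HCl, THF, rt
Reagents that add atoms: water, O
Why: acid-catalysed acetal hydrolysis; dilute acid at room temperature does not isomerise the trisubstituted alkene.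

**Step 5**
Reactants: 7 (4E)-7-chloro-4-methylhept-4-enal; 8 (3-carboxypropyl)triphenylphosphonium bromide
Product: 12 (5Z)-5-[(4E)-7-chloro-4-methylhept-4-en-1-ylidene]oxan-2-one, via ylide carboxylate 9 (not isolated), via β-oxido ylide 10 (not isolated), via hydroxy acid 11 (not isolated)
Conditions: 8, n-BuLi (2 equiv), THF, −78 → 0 °C; 7, −78 °C; s-BuLi (1 equiv), −78 → −30 °C; (CH2O)n, 0 °C → rt; 1 M HCl; TsOH (cat.), CH2Cl2, rt
Reagents that add atoms: formaldehyde (as paraformaldehyde), C=O
Why: Wittig betaine formation, α-lithiation to the β-oxido ylide and trapping with formaldehyde (Corey–Schlosser β-oxido ylide olefination) gives the trisubstituted allylic alcohol with CH2OH cis to the aldehyde-derived chain (Z), and the hydroxy acid closes to the δ-lactone on acid work-up.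

**Step 6**
Reactants: 12 (5Z)-5-[(4E)-7-chloro-4-methylhept-4-en-1-ylidene]oxan-2-one; 13 methyl acetate
Product: 14 methyl (6Z,10E)-13-chloro-6-(hydroxymethyl)-10-methyl-3-oxotrideca-6,10-dienoate
Conditions: LiN(iPr)2 (2.5 equiv), 13, THF, −78 °C; then 12, −78 → −40 °C; AcOH
Reagents that add atoms: none
Why: crossed Claisen acylation of the ester enolate by the lactone, driven by deprotonation of the β-keto ester formed; both alkene geometries are untouched.

**Step 7**
Reactants: 14 methyl (6Z,10E)-13-chloro-6-(hydroxymethyl)-10-methyl-3-oxotrideca-6,10-dienoate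
Product: 15 methyl (6Z,10E)-6-[(acetyloxy)methyl]-13-chloro-10-methyl-3-oxotrideca-6,10-dienoate
Conditions: Ac2O, pyridine, DMAP (cat.), CH2Cl2, 0 °C
Reagents that add atoms: acetic anhydride, CC(=O)OC(C)=O
Why: DMAP-catalysed O-acetylation of the primary allylic alcohol drains the open-chain form from its hemiketal equilibrium under basic conditions that avoid cyclodehydration.

**Step 8**
Reactants: 15 methyl (6Z,10E)-6-[(acetyloxy)methyl]-13-chloro-10-methyl-3-oxotrideca-6,10-dienoate
Product: 16 methyl (1S,4aR,5S,8aS)-4a-[(acetyloxy)methyl]-5-(2-chloroethyl)-6-methylidene-2-oxodecahydronaphthalene-1-carboxylate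
Conditions: Cu(OTf)2 (1.1 equiv), (R,R)-t-Bu-box [2,2'-(propane-2,2-diyl)bis((4R)-4-tert-butyl-4,5-dihydro-1,3-oxazole), 1.2 equiv], Mn(OAc)3·2H2O (2.2 equiv), CF3CH2OH, −10 → 0 °C
Reagents that add atoms: none
Why: Proposed new method: the distorted square-planar copper–bisoxazoline chelate of the β-keto ester is oxidised by trivalent manganese to a chelated α-keto ester radical that cyclises 6-endo then 6-endo through chair transition states (the 6Z alkene gives the trans ring fusion, the 10E alkene puts the chloroethyl group equatorial), the tert-butyl group beside the ketone oxygen blocks the Re face of the radical carbon where the tether must fold so that bonding on the Si face fixes C8a, C4a and C5 as in the target (C1 stays epimerisable), and divalent copper oxidises the final tertiary radical to the less substituted exocyclic alkene; the closest known reaction types are the Mn(OAc)3/Cu(OAc)2 oxidative radical polyene cyclisation of β-keto esters, lanthanide triflate-promoted Mn(OAc)3 cyclisations through chelated radicals, and bisoxazoline Lewis acid-controlled radical cyclisations of β-keto ester radicals.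

**Step 9**
Reactants: 16 methyl (1S,4aR,5S,8aS)-4a-[(acetyloxy)methyl]-5-(2-chloroethyl)-6-methylidene-2-oxodecahydronaphthalene-1-carboxylate
Product: 17 methyl (1R,4aS,5S,8aR)-4a-[(acetyloxy)methyl]-5-(2-chloroethyl)-1-methyl-6-methylidene-2-oxodecahydronaphthalene-1-carboxylate
Conditions: MeI, K2CO3, acetone, rt
Reagents that add atoms: iodomethane, CI
Why: C-methylation of the β-keto ester enolate occurs on the α face, anti to the axial acetoxymethyl group at C4a, which puts the methyl equatorial and the ester axial, as in classical alkylations of 3-oxo-4-carbomethoxy decalins.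

**Step 10**
Reactants: 17 methyl (1R,4aS,5S,8aR)-4a-[(acetyloxy)methyl]-5-(2-chloroethyl)-1-methyl-6-methylidene-2-oxodecahydronaphthalene-1-carboxylate
Product: 19 methyl (1S,4aS,5S,8aR)-4a-[(acetyloxy)methyl]-5-(2-chloroethyl)-1-methyl-6-methylidenedecahydronaphthalene-1-carboxylate, via tosylhydrazone 18 (not isolated)
Conditions: TsNHNH2, EtOH, 60 °C; then catecholborane, CHCl3, 0 °C; NaOAc·3H2O, 60 °C
Reagents that add atoms: none
Why: Caglioti–Kabalka deoxygenation: the tosylhydrazone is reduced by catecholborane and the adduct loses sulfinate and N2 to give CH2 without touching the esters, the chloride, the exocyclic alkene or any stereocentre.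

**Step 11**
Reactants: 20 3-bromooxolan-2-one; 21 benzenethiol
Product: 22 3-(phenylsulfanyl)oxolan-2-one
Conditions: Et3N, CH2Cl2, 0 °C → rt
Reagents that add atoms: none
Why: SN2 displacement of the activated α-bromo lactone by the thiolate.

**Step 12**
Reactants: 19 methyl (1S,4aS,5S,8aR)-4a-[(acetyloxy)methyl]-5-(2-chloroethyl)-1-methyl-6-methylidenedecahydronaphthalene-1-carboxylate; 22 3-(phenylsulfanyl)oxolan-2-one
Product: 25 methyl (1S,4aS,5S,8aR)-4a-[(acetyloxy)methyl]-1-methyl-6-methylidene-5-{2-[2-oxo-3-(phenylsulfanyl)oxolan-3-yl]ethyl}decahydronaphthalene-1-carboxylate, via sodium enolate 23 (not isolated), via primary iodide 24 (not isolated)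
Conditions: 22, NaH, DMF, 0 °C; then 19, NaI, 60 °C
Reagents that add atoms: none
Why: in situ Finkelstein exchange and SN2 C-alkylation of the sulfur-stabilised lactone enolate by the unhindered primary iodide; the new quaternary carbon forms as an epimer mixture that is erased in the next step.

**Step 13**
Reactants: 25 methyl (1S,4aS,5S,8aR)-4a-[(acetyloxy)methyl]-1-methyl-6-methylidene-5-{2-[2-oxo-3-(phenylsulfanyl)oxolan-3-yl]ethyl}decahydronaphthalene-1-carboxylate
Product: 27 methyl (1S,4aS,5S,8aR)-4a-[(acetyloxy)methyl]-1-methyl-6-methylidene-5-[2-(2-oxo-2,5-dihydrofuran-3-yl)ethyl]decahydronaphthalene-1-carboxylate, via sulfoxide 26 (not isolated)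
Conditions: mCPBA (1.0 equiv), CH2Cl2, −78 °C; then toluene, CaCO3, 110 °C
Reagents that add atoms: none
Why: the sulfide is oxidised far faster than the hindered exocyclic alkene at −78 °C, and thermal syn-elimination of the sulfoxide (sulfoxide pyrolysis) toward the ring CH2 gives the endocyclic α-substituted butenolide.

**Compound list**

1 | 2,3-dihydrofuran | C1=COCC1 | starting material
2 | 2-(2-bromoethyl)-1,3-dioxolane | BrCCC1OCCO1 | starting material
3 | 5-lithio-2,3-dihydrofuran | [Li]C1=CCCO1 | intermediate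
4 | 5-[2-(1,3-dioxolan-2-yl)ethyl]-2,3-dihydrofuran | C1CC=C(CCC2OCCO2)O1 | intermediate
5 | (3E)-6-(1,3-dioxolan-2-yl)-4-methylhex-3-en-1-ol | OCC/C=C(\C)CCC1OCCO1 | intermediate
6 | 2-[(3E)-6-chloro-3-methylhex-3-en-1-yl]-1,3-dioxolane | ClCC/C=C(\C)CCC1OCCO1 | intermediate
7 | (4E)-7-chloro-4-methylhept-4-enal | ClCC/C=C(\C)CCC=O | intermediate
8 | (3-carboxypropyl)triphenylphosphonium bromide | OC(=O)CCC[P+](c1ccccc1)(c1ccccc1)c1ccccc1.[Br-] | starting material
9 | lithium 4-(triphenyl-λ5-phosphanylidene)butanoate (ylide carboxylate) | [Li+].[O-]C(=O)CCC=P(c1ccccc1)(c1ccccc1)c1ccccc1 | intermediate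
10 | dilithium (8E)-11-chloro-8-methyl-5-oxido-4-(triphenyl-λ5-phosphanylidene)undec-8-enoate (β-oxido ylide, racemic at C5) | [Li+].[Li+].[O-]C(=O)CCC(=P(c1ccccc1)(c1ccccc1)c1ccccc1)C([O-])CC/C(C)=C/CCCl | intermediate
11 | (4Z,8E)-11-chloro-4-(hydroxymethyl)-8-methylundeca-4,8-dienoic acid | OC(=O)CC/C(CO)=C/CC/C(C)=C/CCCl | intermediate
12 | (5Z)-5-[(4E)-7-chloro-4-methylhept-4-en-1-ylidene]oxan-2-one | O=C1CC/C(=C/CC/C(C)=C/CCCl)CO1 | intermediate
13 | methyl acetate | COC(C)=O | starting material
14 | methyl (6Z,10E)-13-chloro-6-(hydroxymethyl)-10-methyl-3-oxotrideca-6,10-dienoate | COC(=O)CC(=O)CC/C(CO)=C/CC/C(C)=C/CCCl | intermediate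
15 | methyl (6Z,10E)-6-[(acetyloxy)methyl]-13-chloro-10-methyl-3-oxotrideca-6,10-dienoate | COC(=O)CC(=O)CC/C(COC(C)=O)=C/CC/C(C)=C/CCCl | intermediate
16 | methyl (1S,4aR,5S,8aS)-4a-[(acetyloxy)methyl]-5-(2-chloroethyl)-6-methylidene-2-oxodecahydronaphthalene-1-carboxylate (keto form drawn, ester equatorial; in equilibrium with its enol) | C=C1CC[C@@H]2[C@](COC(C)=O)(CCC(=O)[C@H]2C(=O)OC)[C@H]1CCCl | intermediate
17 | methyl (1R,4aS,5S,8aR)-4a-[(acetyloxy)methyl]-5-(2-chloroethyl)-1-methyl-6-methylidene-2-oxodecahydronaphthalene-1-carboxylate | C=C1CC[C@@H]2[C@](COC(C)=O)(CCC(=O)[C@]2(C)C(=O)OC)[C@H]1CCCl | intermediate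
18 | methyl (1R,2E,4aS,5S,8aR)-4a-[(acetyloxy)methyl]-5-(2-chloroethyl)-1-methyl-6-methylidene-2-[2-(4-methylbenzenesulfonyl)hydrazinylidene]decahydronaphthalene-1-carboxylate | C=C1CC[C@@H]2[C@](COC(C)=O)(CC/C(=N\NS(=O)(=O)c3ccc(C)cc3)[C@]2(C)C(=O)OC)[C@H]1CCCl | intermediate
19 | methyl (1S,4aS,5S,8aR)-4a-[(acetyloxy)methyl]-5-(2-chloroethyl)-1-methyl-6-methylidenedecahydronaphthalene-1-carboxylate | C=C1CC[C@@H]2[C@](COC(C)=O)(CCC[C@]2(C)C(=O)OC)[C@H]1CCCl | intermediate
20 | 3-bromooxolan-2-one (racemic) | BrC1CCOC1=O | starting material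
21 | benzenethiol | Sc1ccccc1 | starting material
22 | 3-(phenylsulfanyl)oxolan-2-one (racemic) | O=C1OCCC1Sc1ccccc1 | intermediate
23 | sodium 3-(phenylsulfanyl)-4,5-dihydrofuran-2-olate | [Na+].[O-]C1=C(Sc2ccccc2)CCO1 | intermediate
24 | methyl (1S,4aS,5S,8aR)-4a-[(acetyloxy)methyl]-5-(2-iodoethyl)-1-methyl-6-methylidenedecahydronaphthalene-1-carboxylate | C=C1CC[C@@H]2[C@](COC(C)=O)(CCC[C@]2(C)C(=O)OC)[C@H]1CCI | intermediate
25 | methyl (1S,4aS,5S,8aR)-4a-[(acetyloxy)methyl]-1-methyl-6-methylidene-5-{2-[2-oxo-3-(phenylsulfanyl)oxolan-3-yl]ethyl}decahydronaphthalene-1-carboxylate (both epimers at the oxolane carbon) | C=C1CC[C@@H]2[C@](COC(C)=O)(CCC[C@]2(C)C(=O)OC)[C@H]1CCC1(Sc3ccccc3)CCOC1=O | intermediate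
26 | methyl (1S,4aS,5S,8aR)-4a-[(acetyloxy)methyl]-5-{2-[3-(benzenesulfinyl)-2-oxooxolan-3-yl]ethyl}-1-methyl-6-methylidenedecahydronaphthalene-1-carboxylate (diastereomer mixture at sulfur and the oxolane carbon) | C=C1CC[C@@H]2[C@](COC(C)=O)(CCC[C@]2(C)C(=O)OC)[C@H]1CCC1(S(=O)c3ccccc3)CCOC1=O | intermediate
27 | methyl (1S,4aS,5S,8aR)-4a-[(acetyloxy)methyl]-1-methyl-6-methylidene-5-[2-(2-oxo-2,5-dihydrofuran-3-yl)ethyl]decahydronaphthalene-1-carboxylate | C=C1CC[C@@H]2[C@](COC(C)=O)(CCC[C@]2(C)C(=O)OC)[C@H]1CCC1=CCOC1=O | target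

**Totals**

Total step count: 13. Longest linear sequence: 12 steps (steps 1 to 10, then 12 and 13); step 11 is a one-step side branch.

**Three steps most likely to fail, each with a fallback**

Step 8 (risk: the sense and level of enantio-induction rest on a model, and the enolisable product can be over-oxidised). The fallback sets out from 12 and comes back at 16, replacing catalyst control by a chelation-controlled auxiliary of the kind known for Mn(OAc)3 cyclisations of 8-phenylmenthyl β-keto esters. Commercial (1S,2R,5S)-8-phenylmenthol is acetylated with acetyl chloride to (1S,2R,5S)-5-methyl-2-(2-phenylpropan-2-yl)cyclohexyl acetate F1. Its lithium enolate opens lactone 12 to the 8-phenylmenthyl hydroxy keto ester F2, and acetylation gives the 8-phenylmenthyl acetoxy keto ester F3. Cyclisation with Mn(OAc)3·2H2O, Yb(OTf)3 and Cu(OAc)2 in CF3CH2OH at −5 °C gives the bicyclic 8-phenylmenthyl keto ester F4; in the ytterbium chelate the phenyl ring shields the Re face of the radical carbon. Ester exchange with methanol (DMAP, toluene, 110 °C, possible because C1 is still enolisable) returns the auxiliary and gives 16.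

Step 5 (risk: the β-oxido ylide sequence with a poorly soluble carboxylate-bearing ylide). The fallback sets out from 7 and comes back at 12, building the Z alkene by a sigmatropic shift instead. Commercial 2-bromoallyl alcohol is silylated to [(2-bromoprop-2-en-1-yl)oxy](tert-butyl)dimethylsilane F5. Bromine–lithium exchange (t-BuLi) and addition to 7 give the allylic alcohol F6. Johnson–Claisen rearrangement (MeC(OEt)3, EtCO2H cat., 140 °C) through a chair with the chain equatorial gives the ethyl (4Z,8E)-dienoate F7. Bu4NF removes the silyl group to give the hydroxy ester F8, which lactonises with catalytic TsOH to 12.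

Step 10 (risk: slow hydrazone formation at the ketone flanked by the quaternary carbon). The fallback sets out from 17 and comes back at 19 by radical deoxygenation. NaBH4 reduces the ketone to the equatorial alcohol F9. 1,1'-Thiocarbonyldiimidazole converts it into the imidazole-1-carbothioate F10. Bu3SnH with AIBN in toluene at 80 °C (Barton–McCombie) then gives 19.

**Further compounds**

F1 | step 8 | (1S,2R,5S)-5-methyl-2-(2-phenylpropan-2-yl)cyclohexyl acetate | CC(C)(c1ccccc1)[C@H]1CC[C@H](C)C[C@@H]1OC(C)=O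
F2 | step 8 | (1S,2R,5S)-5-methyl-2-(2-phenylpropan-2-yl)cyclohexyl (6Z,10E)-13-chloro-6-(hydroxymethyl)-10-methyl-3-oxotrideca-6,10-dienoate | CC(C)(c1ccccc1)[C@H]1CC[C@H](C)C[C@@H]1OC(=O)CC(=O)CC/C(CO)=C/CC/C(C)=C/CCCl
F3 | step 8 | (1S,2R,5S)-5-methyl-2-(2-phenylpropan-2-yl)cyclohexyl (6Z,10E)-6-[(acetyloxy)methyl]-13-chloro-10-methyl-3-oxotrideca-6,10-dienoate | CC(C)(c1ccccc1)[C@H]1CC[C@H](C)C[C@@H]1OC(=O)CC(=O)CC/C(COC(C)=O)=C/CC/C(C)=C/CCCl
F4 | step 8 | (1S,2R,5S)-5-methyl-2-(2-phenylpropan-2-yl)cyclohexyl (1S,4aR,5S,8aS)-4a-[(acetyloxy)methyl]-5-(2-chloroethyl)-6-methylidene-2-oxodecahydronaphthalene-1-carboxylate | C=C1CC[C@@H]2[C@](COC(C)=O)(CCC(=O)[C@H]2C(=O)O[C@H]3C[C@@H](C)CC[C@@H]3C(C)(C)c4ccccc4)[C@H]1CCCl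
F5 | step 5 | [(2-bromoprop-2-en-1-yl)oxy](tert-butyl)dimethylsilane | C=C(Br)CO[Si](C)(C)C(C)(C)C
F6 | step 5 | (6E)-2-({[tert-butyl(dimethyl)silyl]oxy}methyl)-9-chloro-6-methylnona-1,6-dien-3-ol (racemic) | C=C(CO[Si](C)(C)C(C)(C)C)C(O)CC/C(C)=C/CCCl
F7 | step 5 | ethyl (4Z,8E)-4-({[tert-butyl(dimethyl)silyl]oxy}methyl)-11-chloro-8-methylundeca-4,8-dienoate | CCOC(=O)CC/C(CO[Si](C)(C)C(C)(C)C)=C/CC/C(C)=C/CCCl
F8 | step 5 | ethyl (4Z,8E)-11-chloro-4-(hydroxymethyl)-8-methylundeca-4,8-dienoate | CCOC(=O)CC/C(CO)=C/CC/C(C)=C/CCCl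
F9 | step 10 | methyl (1R,2S,4aS,5S,8aR)-4a-[(acetyloxy)methyl]-5-(2-chloroethyl)-2-hydroxy-1-methyl-6-methylidenedecahydronaphthalene-1-carboxylate | C=C1CC[C@@H]2[C@](COC(C)=O)(CC[C@H](O)[C@]2(C)C(=O)OC)[C@H]1CCCl
F10 | step 10 | methyl (1R,2S,4aS,5S,8aR)-4a-[(acetyloxy)methyl]-5-(2-chloroethyl)-2-[(1H-imidazole-1-carbothioyl)oxy]-1-methyl-6-methylidenedecahydronaphthalene-1-carboxylate | C=C1CC[C@@H]2[C@](COC(C)=O)(CC[C@H](OC(=S)n3ccnc3)[C@]2(C)C(=O)OC)[C@H]1CCCl
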